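## Retrosynthetic overview

1. Target ⇒ mono-silyl ether ⇒ Horner–Wadsworth–Emmons disconnection of the dienoate C2=C3 bond into a lactone-bound phosphonoacetate and an (E)-2-methyl-enal carrying the diol stereocentre.
2. Enal ⇒ 4-silyloxybutanal + formaldehyde (aminocatalytic α-hydroxymethylation), trapped in the same pot by a Wittig reagent.
3. Phosphonoacetate ⇒ cis-5-hydroxy-δ-lactone ⇒ 5-PMB-oxy-5,6-dihydropyran-2-one (ring-alkene hydrogenation, PMB removal).
4. Dihydropyranone (the only ring, made in one step) ⇒ NHC-catalysed [4+2] annulation of an anti-2,4-dimethyl aldehyde with a γ-alkoxy ynal, setting both ring stereocentres.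
5. Aldehyde ⇒ penta-1,4-diene by two Zr-catalysed asymmetric carboaluminations, the first telescoped with Pd coupling to (E)-2-bromobut-2-ene.

Assumption: penta-1,4-diene, isomerically pure (E)-2-bromobut-2-ene, 4-methoxybenzyl propargyl ether, diethylphosphonoacetic acid, 4-(tert-butyldimethylsilyloxy)butanal, 2-(triphenylphosphoranylidene)propanal and both antipodes of every catalyst are purchased; lactone atoms are numbered O1, C2(=O), C3–C6; the precatalyst of the new annulation is used as the enantiomer that delivers the drawn configuration.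

## Route

Step 1
Reactants: 1 penta-1,4-diene; 2 (E)-2-bromobut-2-ene
Product: 4 (4R,6E)-4,6-dimethylocta-1,6-diene, via alkylalane 3 (not isolated)
Conditions: 1 (3 equiv), Me3Al, (−)-(NMI)2ZrCl2 [NMI = 1-neomenthylindenyl] (4 mol%), (MeAlO)n (20 mol%), CH2Cl2, 0 °C to rt; evaporate; then 2, Zn(OTf)2 (0.3 equiv), PdCl2(DPEphos) (3 mol%), i-Bu2AlH (6 mol%), DMF, rt to 50 °C
Reagents that add atoms: trimethylaluminium C[Al](C)C
Why: Zr-catalysed asymmetric carboalumination of one terminal alkene sets the first stereocentre under catalyst control (methyl to the internal carbon, expected ca. 75–80% ee, upgraded in step 2), and the isoalkylalane then undergoes Negishi-type Pd-catalysed cross-coupling with the alkenyl bromide with retention of the E geometry.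

Step 2
Reactants: 4 (4R,6E)-4,6-dimethylocta-1,6-diene
Product: 6 (2R,4R,6E)-2,4,6-trimethyloct-6-en-1-ol, via alkylalane 5 (not isolated)
Conditions: Me3Al, (−)-(NMI)2ZrCl2 (5 mol%), (MeAlO)n (20 mol%), CH2Cl2, 0 °C to rt; then O2, 0 °C to rt; aqueous work-up; chromatography to remove the syn isomers
Reagents that add atoms: trimethylaluminium C[Al](C)C; dioxygen O=O
Why: A second Zr-catalysed asymmetric carboalumination on the remaining terminal alkene (the trisubstituted alkene is inert) with the same catalyst antipode places the new methyl anti to the first by catalyst control, O2 oxidises the C–Al bond to the alcohol, and removing the syn diastereomers raises the ee to an expected >95% (statistical amplification).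

Step 3
Reactants: 6 (2R,4R,6E)-2,4,6-trimethyloct-6-en-1-ol
Product: 7 (2R,4R,6E)-2,4,6-trimethyloct-6-enal
Conditions: TEMPO (10 mol%), PhI(OAc)2, CH2Cl2, rt; used directly
Reagents that add atoms: none
Why: Oxoammonium (TEMPO/PhI(OAc)2) oxidation gives the aldehyde under non-basic conditions that neither epimerise the α-stereocentre nor touch the alkene.

Step 4
Reactants: 8 1-methoxy-4-[(prop-2-yn-1-yloxy)methyl]benzene
Product: 10 4-[(4-methoxybenzyl)oxy]but-2-ynal, via lithium acetylide 9 (not isolated)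
Conditions: n-BuLi, THF, −78 °C; DMF, −78 to 0 °C; inverse quench into aq. KH2PO4
Reagents that add atoms: N,N-dimethylformamide CN(C)C=O
Why: Formylation of a lithium acetylide with DMF followed by a buffered inverse quench is the standard ynal synthesis.

Step 5
Reactants: 7 (2R,4R,6E)-2,4,6-trimethyloct-6-enal; 10 4-[(4-methoxybenzyl)oxy]but-2-ynal
Product: 12 (5R,6R)-6-[(2R,4R,6E)-4,6-dimethyloct-6-en-2-yl]-5-[(4-methoxybenzyl)oxy]-5,6-dihydro-2H-pyran-2-one, via azolium dienolate 11 (not isolated)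
Conditions: cis-2-mesityl-5a,10b-dihydro-4H,6H-indeno[2,1-b][1,2,4]triazolo[4,3-d][1,4]oxazin-2-ium chloride (15 mol%, one antipode, chosen for the 5R,6R lactone), i-Pr2NEt (30 mol%), 4 Å MS, toluene, 0 °C to rt, slow addition of 10 (1.5 equiv)
Reagents that add atoms: none
Why: Proposed new method: the carbene adds to ynal 10 and the Breslow intermediate undergoes the known internal redox to the (E)-α,β-unsaturated acyl azolium, whose γ-CH2 is deprotonated to the γ-alkoxy azolium dienolate 11; its γ-carbon attacks aldehyde 7 through an endo, closed [4+2]-type transition state in which the indane wall of the catalyst shields one dienolate face, and the resulting alkoxide acylates on the acyl azolium, closing the δ-lactone and releasing the carbene, so that C5 and C6 are set cis by catalyst control (the α-methyl centre of 7 is a spectator and attack is required on its anti-Felkin face); the closest known reactions are NHC-catalysed formal [4+2] annulations of azolium dienolates (from enals plus oxidant or from unsaturated acid derivatives) with trifluoromethyl ketones or isatins giving 5,6-dihydropyran-2-ones, and the redox activation of ynals to unsaturated acyl azoliums, while new here are the unactivated α-branched aliphatic aldehyde as 2π partner and the γ-alkoxy dienolate that creates two adjacent stereocentres.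

Step 6
Reactants: 12 (5R,6R)-6-[(2R,4R,6E)-4,6-dimethyloct-6-en-2-yl]-5-[(4-methoxybenzyl)oxy]-5,6-dihydro-2H-pyran-2-one
Product: 13 (5R,6R)-6-[(2R,4R,6E)-4,6-dimethyloct-6-en-2-yl]-5-[(4-methoxybenzyl)oxy]tetrahydro-2H-pyran-2-one
Conditions: H2 (1 atm), RhCl(PPh3)3 (5 mol%), toluene, rt
Reagents that add atoms: none
Why: Homogeneous hydrogenation with RhCl(PPh3)3 saturates the cis-disubstituted conjugated ring alkene far faster than the trisubstituted side-chain alkene and does not hydrogenolyse the PMB ether or disturb the stereocentres.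

Step 7
Reactants: 13 (5R,6R)-6-[(2R,4R,6E)-4,6-dimethyloct-6-en-2-yl]-5-[(4-methoxybenzyl)oxy]tetrahydro-2H-pyran-2-one
Product: 14 (5R,6R)-6-[(2R,4R,6E)-4,6-dimethyloct-6-en-2-yl]-5-hydroxytetrahydro-2H-pyran-2-one
Conditions: DDQ (1.3 equiv), CH2Cl2/pH 7 phosphate buffer, 0 °C; used directly
Reagents that add atoms: none
Why: Oxidative PMB ether cleavage with DDQ under buffered neutral conditions frees the C5 alcohol without the acid or base that would promote translactonisation to the γ-lactone.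

Step 8
Reactants: 14 (5R,6R)-6-[(2R,4R,6E)-4,6-dimethyloct-6-en-2-yl]-5-hydroxytetrahydro-2H-pyran-2-one; 15 2-(diethoxyphosphoryl)acetic acid
Product: 16 (2R,3R)-2-[(2R,4R,6E)-4,6-dimethyloct-6-en-2-yl]-6-oxotetrahydro-2H-pyran-3-yl 2-(diethoxyphosphoryl)acetate
Conditions: DCC, DMAP (5 mol%), CH2Cl2, 0 °C to rt
Reagents that add atoms: none
Why: Steglich-type esterification in which DCC-activated phosphonoacetic acid acylates the hindered secondary alcohol rapidly with retention at C5.

Step 9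
Reactants: 17 4-[(tert-butyldimethylsilyl)oxy]butanal; 18 2-(triphenyl-λ5-phosphanylidene)propanal
Product: 20 (2E,4R)-6-[(tert-butyldimethylsilyl)oxy]-4-(hydroxymethyl)-2-methylhex-2-enal, via hydroxymethyl aldehyde 19 (not isolated)
Conditions: aq. HCHO (37%, 3 equiv), (R)-α,α-diphenylprolinol trimethylsilyl ether (15 mol%), pH 7 phosphate buffer, toluene, rt; phase separation; then 18 (2 equiv), toluene, 45 °C
Reagents that add atoms: formaldehyde C=O
Why: Enamine catalysis, in which the E-enamine of the (R)-diarylprolinol silyl ether attacks formaldehyde from the face opposite the bulky diphenyl(silyloxy)methyl group (α-hydroxymethylation, S α-centre, expected ca. 90–95% ee), and the sensitive β-hydroxy aldehyde is trapped in the same pot by an E-selective Wittig olefination; the α-branched enal formed does not condense with the bulky amine, so the γ-stereocentre is safe.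

Step 10
Reactants: 16 (2R,3R)-2-[(2R,4R,6E)-4,6-dimethyloct-6-en-2-yl]-6-oxotetrahydro-2H-pyran-3-yl 2-(diethoxyphosphoryl)acetate; 20 (2E,4R)-6-[(tert-butyldimethylsilyl)oxy]-4-(hydroxymethyl)-2-methylhex-2-enal
Product: 21 (2R,3R)-2-[(2R,4R,6E)-4,6-dimethyloct-6-en-2-yl]-6-oxotetrahydro-2H-pyran-3-yl (2E,4E,6R)-8-[(tert-butyldimethylsilyl)oxy]-6-(hydroxymethyl)-4-methylocta-2,4-dienoate
Conditions: LiCl, i-Pr2NEt, MeCN, rt
Reagents that add atoms: none
Why: Horner–Wadsworth–Emmons olefination under Masamune–Roush conditions is mild enough for the lactone, the epimerisable centres and the free primary alcohol, and gives the new (2E) double bond, completing the (2E,4E)-dienoate.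

Step 11
Reactants: 21 (2R,3R)-2-[(2R,4R,6E)-4,6-dimethyloct-6-en-2-yl]-6-oxotetrahydro-2H-pyran-3-yl (2E,4E,6R)-8-[(tert-butyldimethylsilyl)oxy]-6-(hydroxymethyl)-4-methylocta-2,4-dienoate
Product: 22 (2R,3R)-2-[(2R,4R,6E)-4,6-dimethyloct-6-en-2-yl]-6-oxotetrahydro-2H-pyran-3-yl (2E,4E,6R)-8-hydroxy-6-(hydroxymethyl)-4-methylocta-2,4-dienoate
Conditions: HF·pyridine, pyridine, THF, 0 °C to rt
Reagents that add atoms: none
Why: Fluoride-mediated cleavage of the primary silyl ether under buffered, weakly acidic conditions leaves both esters and the diene intact and avoids base-induced oxa-Michael addition or acyl migration.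

## Compound list

1 | penta-1,4-diene | C=CCC=C | starting material
2 | (E)-2-bromobut-2-ene | C/C=C(\C)Br | starting material
3 | dimethyl[(2R)-2-methylpent-4-en-1-yl]alumane | C[Al](C)C[C@H](C)CC=C | intermediate (not isolated)
4 | (4R,6E)-4,6-dimethylocta-1,6-diene | C/C=C(\C)C[C@H](C)CC=C | intermediate
5 | dimethyl[(2R,4R,6E)-2,4,6-trimethyloct-6-en-1-yl]alumane | C/C=C(\C)C[C@H](C)C[C@@H](C)C[Al](C)C | intermediate (not isolated)
6 | (2R,4R,6E)-2,4,6-trimethyloct-6-en-1-ol | C/C=C(\C)C[C@H](C)C[C@@H](C)CO | intermediate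
7 | (2R,4R,6E)-2,4,6-trimethyloct-6-enal | C/C=C(\C)C[C@H](C)C[C@@H](C)C=O | intermediate
8 | 1-methoxy-4-[(prop-2-yn-1-yloxy)methyl]benzene (4-methoxybenzyl propargyl ether) | C#CCOCc1ccc(OC)cc1 | starting material
9 | {3-[(4-methoxybenzyl)oxy]prop-1-yn-1-yl}lithium | [Li]C#CCOCc1ccc(OC)cc1 | intermediate (not isolated)
10 | 4-[(4-methoxybenzyl)oxy]but-2-ynal | O=CC#CCOCc1ccc(OC)cc1 | intermediate
11 | (1Z,3E)-4-[(4-methoxybenzyl)oxy]-1-[cis-2-mesityl-5a,10b-dihydro-4H,6H-indeno[2,1-b][1,2,4]triazolo[4,3-d][1,4]oxazin-2-ium-1-yl]buta-1,3-dien-1-olate (azolium dienolate; hand of the catalyst not drawn) | [O-]/C(=C\C=C\OCc1ccc(OC)cc1)c1[n+](-c2c(C)cc(C)cc2C)nc2COC3Cc4ccccc4C3n12 | intermediate (not isolated)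
12 | (5R,6R)-6-[(2R,4R,6E)-4,6-dimethyloct-6-en-2-yl]-5-[(4-methoxybenzyl)oxy]-5,6-dihydro-2H-pyran-2-one | C/C=C(\C)C[C@H](C)C[C@@H](C)[C@H]1OC(=O)C=C[C@H]1OCc1ccc(OC)cc1 | intermediate
13 | (5R,6R)-6-[(2R,4R,6E)-4,6-dimethyloct-6-en-2-yl]-5-[(4-methoxybenzyl)oxy]tetrahydro-2H-pyran-2-one | C/C=C(\C)C[C@H](C)C[C@@H](C)[C@H]1OC(=O)CC[C@H]1OCc1ccc(OC)cc1 | intermediate
14 | (5R,6R)-6-[(2R,4R,6E)-4,6-dimethyloct-6-en-2-yl]-5-hydroxytetrahydro-2H-pyran-2-one | C/C=C(\C)C[C@H](C)C[C@@H](C)[C@H]1OC(=O)CC[C@H]1O | intermediate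
15 | 2-(diethoxyphosphoryl)acetic acid | OC(=O)CP(=O)(OCC)OCC | starting material
16 | (2R,3R)-2-[(2R,4R,6E)-4,6-dimethyloct-6-en-2-yl]-6-oxotetrahydro-2H-pyran-3-yl 2-(diethoxyphosphoryl)acetate | C/C=C(\C)C[C@H](C)C[C@@H](C)[C@H]1OC(=O)CC[C@H]1OC(=O)CP(=O)(OCC)OCC | intermediate
17 | 4-[(tert-butyldimethylsilyl)oxy]butanal | O=CCCCO[Si](C)(C)C(C)(C)C | starting material
18 | 2-(triphenyl-λ5-phosphanylidene)propanal | CC(C=O)=P(c1ccccc1)(c1ccccc1)c1ccccc1 | starting material
19 | (2S)-4-[(tert-butyldimethylsilyl)oxy]-2-(hydroxymethyl)butanal | O=C[C@H](CO)CCO[Si](C)(C)C(C)(C)C | intermediate (not isolated)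
20 | (2E,4R)-6-[(tert-butyldimethylsilyl)oxy]-4-(hydroxymethyl)-2-methylhex-2-enal | O=C/C(C)=C/[C@H](CO)CCO[Si](C)(C)C(C)(C)C | intermediate
21 | (2R,3R)-2-[(2R,4R,6E)-4,6-dimethyloct-6-en-2-yl]-6-oxotetrahydro-2H-pyran-3-yl (2E,4E,6R)-8-[(tert-butyldimethylsilyl)oxy]-6-(hydroxymethyl)-4-methylocta-2,4-dienoate | C/C=C(\C)C[C@H](C)C[C@@H](C)[C@H]1OC(=O)CC[C@H]1OC(=O)/C=C/C(C)=C/[C@H](CO)CCO[Si](C)(C)C(C)(C)C | intermediate
22 | (2R,3R)-2-[(2R,4R,6E)-4,6-dimethyloct-6-en-2-yl]-6-oxotetrahydro-2H-pyran-3-yl (2E,4E,6R)-8-hydroxy-6-(hydroxymethyl)-4-methylocta-2,4-dienoate | C/C=C(\C)C[C@H](C)C[C@@H](C)[C@H]1OC(=O)CC[C@H]1OC(=O)/C=C/C(C)=C/[C@H](CO)CCO | target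

## Step count and risks

Total steps: 11. Longest linear sequence: 9 (steps 1, 2, 3, 5, 6, 7, 8, 10, 11).

**Step 5 (the proposed new annulation).** Aldehyde 7 may be too weak an electrophile for the azolium dienolate, which can instead oligomerise with its own acyl azolium. The trans lactone or the Felkin diastereomer may dominate, and 7 may epimerise. The fallback uses known chemistry, sets out from 7 and comes back at 14. Aldehyde 7 is stirred in toluene at room temperature with (Z)-2-[3-(methoxymethoxy)prop-2-en-1-yl]-4,4,5,5-tetramethyl-1,3,2-dioxaborolane F1 (from allyl methoxymethyl ether, s-BuLi, THF, −78 °C, then 2-isopropoxy-4,4,5,5-tetramethyl-1,3,2-dioxaborolane), optionally with 5 mol% of a chiral phosphoric acid. The chair transition state of this (Z)-γ-alkoxyallylboronate gives the syn diol monoether, and its known anti-Felkin preference with α-methyl aldehydes delivers (3R,4R,5R,7R,9E)-3-(methoxymethoxy)-5,7,9-trimethylundeca-1,9-dien-4-ol F2. Cross-metathesis with methyl acrylate (second-generation Hoveyda–Grubbs catalyst, CH2Cl2, 40 °C) gives methyl (2E,4R,5R,6R,8R,10E)-5-hydroxy-4-(methoxymethoxy)-6,8,10-trimethyldodeca-2,10-dienoate F3. Hydrogenation (H2, RhCl(PPh3)3, toluene) gives methyl (4R,5R,6R,8R,10E)-5-hydroxy-4-(methoxymethoxy)-6,8,10-trimethyldodec-10-enoate F4, which lactonises with PPTS in warm toluene to (5R,6R)-6-[(2R,4R,6E)-4,6-dimethyloct-6-en-2-yl]-5-(methoxymethoxy)tetrahydro-2H-pyran-2-one F5. Me2BBr (CH2Cl2, −78 °C, NaHCO3 quench) removes the acetal to give 14.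

**Step 9 (one-pot hydroxymethylation and Wittig).** The formyl-stabilised ylide needs warming, and the β-hydroxy aldehyde 19 can dehydrate or racemise before it is trapped. The fallback sets out from 17 and comes back at 20. The hydroxymethylation is run as in step 9 to 19, which is trapped at room temperature with the more reactive ethyl 2-(triphenylphosphoranylidene)propanoate to give ethyl (2E,4R)-6-[(tert-butyldimethylsilyl)oxy]-4-(hydroxymethyl)-2-methylhex-2-enoate F6. Reduction with i-Bu2AlH (CH2Cl2, −78 °C) gives (2E,4R)-4-{2-[(tert-butyldimethylsilyl)oxy]ethyl}-2-methylpent-2-ene-1,5-diol F7. MnO2 (CH2Cl2, rt) oxidises only the allylic alcohol to give 20.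

**Step 7 (liberating the 5-hydroxy-δ-lactone).** Free 14 can translactonise to the more stable γ-lactone before or during acylation. The fallback sets out from 12 and comes back at 16, so that the saturated hydroxy-lactone is never formed. DDQ (CH2Cl2/pH 7 buffer, 0 °C) on 12 gives (5R,6R)-6-[(2R,4R,6E)-4,6-dimethyloct-6-en-2-yl]-5-hydroxy-5,6-dihydro-2H-pyran-2-one F8, a class of unsaturated hydroxy-lactone that is known to be isolable and acylable. Esterification with 15 (DCC, CH2Cl2) gives (2R,3R)-2-[(2R,4R,6E)-4,6-dimethyloct-6-en-2-yl]-6-oxo-3,6-dihydro-2H-pyran-3-yl 2-(diethoxyphosphoryl)acetate F9. Hydrogenation of the ring alkene (H2, RhCl(PPh3)3, toluene) then gives 16.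

## Further compounds

F1 | step 5 | (Z)-2-[3-(methoxymethoxy)prop-2-en-1-yl]-4,4,5,5-tetramethyl-1,3,2-dioxaborolane | COCO/C=C\CB1OC(C)(C)C(C)(C)O1
F2 | step 5 | (3R,4R,5R,7R,9E)-3-(methoxymethoxy)-5,7,9-trimethylundeca-1,9-dien-4-ol | C/C=C(\C)C[C@H](C)C[C@@H](C)[C@@H](O)[C@H](OCOC)C=C
F3 | step 5 | methyl (2E,4R,5R,6R,8R,10E)-5-hydroxy-4-(methoxymethoxy)-6,8,10-trimethyldodeca-2,10-dienoate | C/C=C(\C)C[C@H](C)C[C@@H](C)[C@@H](O)[C@H](OCOC)/C=C/C(=O)OC
F4 | step 5 | methyl (4R,5R,6R,8R,10E)-5-hydroxy-4-(methoxymethoxy)-6,8,10-trimethyldodec-10-enoate | C/C=C(\C)C[C@H](C)C[C@@H](C)[C@@H](O)[C@H](OCOC)CCC(=O)OC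
F5 | step 5 | (5R,6R)-6-[(2R,4R,6E)-4,6-dimethyloct-6-en-2-yl]-5-(methoxymethoxy)tetrahydro-2H-pyran-2-one | C/C=C(\C)C[C@H](C)C[C@@H](C)[C@H]1OC(=O)CC[C@H]1OCOC
F6 | step 9 | ethyl (2E,4R)-6-[(tert-butyldimethylsilyl)oxy]-4-(hydroxymethyl)-2-methylhex-2-enoate | CCOC(=O)/C(C)=C/[C@H](CO)CCO[Si](C)(C)C(C)(C)C
F7 | step 9 | (2E,4R)-4-{2-[(tert-butyldimethylsilyl)oxy]ethyl}-2-methylpent-2-ene-1,5-diol | OC/C(C)=C/[C@H](CO)CCO[Si](C)(C)C(C)(C)C
F8 | step 7 | (5R,6R)-6-[(2R,4R,6E)-4,6-dimethyloct-6-en-2-yl]-5-hydroxy-5,6-dihydro-2H-pyran-2-one | C/C=C(\C)C[C@H](C)C[C@@H](C)[C@H]1OC(=O)C=C[C@H]1O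
F9 | step 7 | (2R,3R)-2-[(2R,4R,6E)-4,6-dimethyloct-6-en-2-yl]-6-oxo-3,6-dihydro-2H-pyran-3-yl 2-(diethoxyphosphoryl)acetate | C/C=C(\C)C[C@H](C)C[C@@H](C)[C@H]1OC(=O)C=C[C@H]1OC(=O)CP(=O)(OCC)OCC
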